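(Readings and results are calculated for an exercise.)

You start from a leftover: at 3.00 min the south run, the very flask asked about, still holds 87.8% of its electrophile.

- south: electrophile 0.050 M; nucleophile 0.0525 M; buffer base 0.15 M; buffer acid 5 mM; the very flask that is asked about, followed so far
- flask: electrophile 0.050 M; nucleophile 0.0525 M; buffer base 0.150 M; buffer acid 5.00 mM; time 8.0 min

south run (percent of the electrophile charged)

| time / min | electrophile / % | product / % |
|---|---|---|
| 0.167 | 98.0 | 1.4 |
| 0.500 | 98.1 | 2.6 |
| 0.833 | 97.9 | 2.9 |
| 1.33 | 93.5 | 5.8 |
| 2.00 | 93.0 | 9.2 |
| 2.50 | 90.7 | 9.0 |
| 3.00 | 87.8 | 10.7 |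

(readings scatter by 1 percentage point)

- part of the electrophile that has reacted at 8.0 min
- pH of the solution at 8.0 min

- acid is the free proton; pH is minus the decimal logarithm of its molar concentration
- what is said of product includes crystals
- crystals is a solid; its amount is given per volume of the solution
- steps under discussion: buffer acid <-> buffer base + acid; protonated nucleophile <-> nucleophile + acid; crystals <-> product; electrophile + nucleophile -> acid + product + leaving group
- the earlier runs do not show the pH; that part of a forecast is a guess

Each turnover uses one electrophile and one nucleophile. The nucleophile's excess is small, 2.50 mM on 0.050 M, so treat it as a correction: take both amounts at the mean of their charges. Then the inverse of the fraction left, minus one, grows in step with time. That growth per minute, divided by the mean charge, is the pairing constant (the second-order rate constant), which this reading puts at 0.904 L mol⁻¹ min⁻¹. Carried to 8.0 min, my reckoning gives 27.0% reacted, with the scatter of that one reading on it. No run shows the pH, so I reckon none.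

The forecast says 24%, less than mine, and pH 7, noting “so the absolute pH is a guess”.

The flask gives 26.3% and pH 6.28.

    buffer acid ⇌ buffer base + acid, settled at all times (K = 4.00 × 10⁻⁶ M)
    protonated nucleophile ⇌ nucleophile + acid, settled at all times (K = 1.00 × 10⁻⁴ M)
    crystals ⇌ product, rate k3*(cs3 - [product]) while solid is left; crystals form when [product] > cs3 (solubility = 1.30 mM, k = 0.0128 s⁻¹)
    electrophile + nucleophile → acid + product + leaving group (k = 0.0141 L mol⁻¹ s⁻¹)

The leftover of 74% at 8.00 min gives, by the same reckoning, 0.871 L mol⁻¹ min⁻¹. The main reason this flask has gone no further is the time allowed: left until 80.0 min, it reaches 79.3%, not 26.3%. With 0.13 M of nucleophile the charges differ widely, so the constant goes into an exponential of constant, charge difference and time. That gives a ratio of fractions left, nucleophile to electrophile, of 1.78. That flask shows 1.70, with 53.7% reacted.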